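Count, for each flask, how many substrate lifetimes fit into its time.

in all of them: substrate 0.20 M
- maple: partner 0.20 M; temperature 80 °C; run made earlier
- cedar: partner 0.45 M; temperature 108 °C; run made earlier
- autumn: partner 0.300 M; temperature 85 °C; time 50 min
- noon: partner 0.300 M; temperature 130 °C; time 50 min
- summer: partner 0.300 M; temperature 100 °C; time 50 min
- dawn: partner 0.300 M; temperature 115 °C; time 50 min

- maple (time / min: target / %, substrate / %): 12.0: 0, 98.0; 25.0: 0.2, 95.7; 40.0: 0.3, 93.3; 50.0: 0.5, 91.9; 60.0: 0.2, 90.0
- cedar (time / min: target / %, substrate / %): 1.50: 0.2, 95.5; 3.00: 0.7, 90.5; 5.00: 1.6, 84.6; 10.0: 4.3, 71.7; 20.0: 10.7, 51.7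

(readings scatter by 0.3 percentage points)

- which flask leads in amount of target, in percent of the substrate charged ("all alike" within 1.5 percentage points) (autumn / noon / summer / dawn / all alike)
- how much target is there at the end, in percent of the substrate charged: autumn
- how much target is there at the end, in percent of the substrate charged: noon
- how much target is there at the end, in percent of the substrate charged: summer
- how much target is there at the end, in percent of the substrate charged: dawn

- what was read earlier has a scatter of 0.3 percentage points, one standard deviation

Two times matter here: the substrate's first-order life and the time of the flask. In the cedar run the constant read at 5.00 min, 0.0334 min⁻¹, matches the one read at 20.0 min, 0.0330 min⁻¹, so this reckoning takes the loss as independent of partner. The maple run reads 0.00176 min⁻¹ at 60.0 min, and the two runs together give an activation energy of 117 kJ mol⁻¹.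

The flask time over the substrate life is θ, the Damköhler number, and the substrate left is exp(−θ). For autumn, summer, dawn and noon, θ is 0.153, 0.746, 3.21 and 12.4.

In the cedar run target lags behind the substrate's loss. Its share of the lost substrate in the cedar run is 10.4 % at θ = 0.167 and 22.2 % at θ = 0.660. Carrying these shares over, although partner and temperature differ, gives about 1.48 % for autumn and 11.7 % for summer. Dawn and noon lie beyond the readings, and the later share, carried over in the same way, gives about 21.3 % and 22.2 %. This reckoning expects noon to lead, with θ the highest, on the assumption that the share keeps rising.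

The forecast, which differs from this reckoning, names noon and gives 0.8 %, 40 %, 8.5 % and 29 % for autumn, noon, summer and dawn, noting that “Target lags and stays far below substrate lost”.

The flasks give 1.89 %, 31.2 %, 10.7 % and 23.7 % in the same order, and noon leads.

    target ⇌ isomer of the product (K = 1.90, k = 0.0497 min⁻¹, Ea = 104 kJ mol⁻¹, ΔH = −21.0 kJ mol⁻¹)
    2 open intermediate → homo product (k = 0.0476 M⁻¹ min⁻¹, Ea = 84.0 kJ mol⁻¹)
    substrate → open intermediate (k = 0.0149 min⁻¹, Ea = 119 kJ mol⁻¹)
    open intermediate + second intermediate → target (k = 0.0673 M⁻¹ min⁻¹, Ea = 72.0 kJ mol⁻¹)
    partner → second intermediate (k = 0.476 min⁻¹, Ea = 96.0 kJ mol⁻¹)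
    (constants at 100 °C)

The summer flask holds 47.5 % substrate at 50 min, and its θ leaves 47.4 %. Its target is 20.4 % of the substrate lost. The autumn charge run at 110 °C for 50 min has θ = 2.00, which leaves 13.5 %, and that flask holds 13.2 % substrate.

The numbers in the tables come from a simulation with made-up constants; noise was put on by code.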